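**Ret­ro­syn­thet­ic overview**

1. Target ⇐ hydrogenolysis of seven benzyl ethers ⇐ acylation of the C3 alcohol of a benzyl-protected (2R,3R)-cis-flavan-3-ol with tri-O-benzylgalloyl chloride (ring D arrives intact).
2. cis-Flavan-3-ol ⇐ racemic flavan-3-one by asymmetric hydrogenation with dynamic kinetic resolution, which sets C2 and C3 together; the ketone ⇐ hydrolysis of a 3-methoxy-2H-chromene.
3. 3-Methoxy-2H-chromene ⇐ 3,5-bis(benzyloxy)benzyne + (Z)-α-methoxycinnamaldehyde of ring B: formal [2+2] of the C=O across the aryne forms C4–C4a and O1–C8a, the benzoxete opens to an o-quinone methide (ring A dearomatized), and oxa-6π closure forms O1–C2 and ring C.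
4. Enabling feature: ring C is a pyran fused to ring A through the adjacent carbons C4a and C8a, which carry the C4 methylene and the ether oxygen O1, and ring A is oxygenated at C5 and C7; in the C4a≡C8a aryne the C5 oxygen next to C4a sends the carbonyl oxygen to C8a and the carbon to C4a, and the C3 oxygen α to C2 makes C2 epimerizable at the ketone level.
5. Ring order: rings A, B and D are bought as arenes; ring C is the only ring made, last, in the key step (the aryne precursor comes from 3,5-bis(benzyloxy)phenol, the enal from methyl 3,5-dihydroxy-4-methoxybenzoate).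

Key step: step 10

Remark: flavan numbering is used (O1, C2, C3, C4, C4a, C5–C8, C8a; ring A benzo ring, ring B the C2 aryl, ring C the pyran, ring D the galloyl ring); compounds 1, 9, 13 and 23 are taken as purchasable; the antipode of the ruthenium catalyst in step 12 that leads to the (2R,3R) series is to be assigned in a pilot run, the (S)/(S) form being written as a placeholder.

**Route**

Step 1
Reactants: 1 3,5-bis(benzyloxy)phenol
Product: 2 3,5-bis(benzyloxy)phenyl N-isopropylcarbamate
Conditions: i-PrNCO (1.5 equiv), Et3N (0.2 equiv), CH2Cl2, 23 °C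
Reagents that add atoms: isopropyl isocyanate, CC(C)N=C=O
Why: Base-catalysed addition of the phenol to the isocyanate (carbamoylation) should install a strong directing group for ortho metalation that is later removable under mild E1cB conditions; no stereocentre is formed.

Step 2
Reactants: 2 3,5-bis(benzyloxy)phenyl N-isopropylcarbamate
Product: 6 3,5-bis(benzyloxy)-2-(trimethylsilyl)phenyl N-isopropylcarbamate, via N-silyl carbamate 3 (not isolated), via aryllithium 4 (not isolated), via C-silylated N-silyl carbamate 5 (not isolated)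
Conditions: TBSOTf, TMEDA, Et2O, 0 → 23 °C; n-BuLi, TMEDA, −78 °C; TMSCl, −78 → 23 °C; aq. NaHSO4
Reagents that add atoms: chlorotrimethylsilane, C[Si](C)(C)Cl
Why: Directed ortho metalation: after in situ N-silylation (masks N–H and suppresses anionic Fries rearrangement), n-BuLi/TMEDA should lithiate the position flanked by the carbamate and a benzyloxy group (cooperating directing groups, low temperature keeping benzylic lithiation slow), TMSCl traps the aryllithium and the N–Si bond is cleaved on acidic work-up; no stereocentre is formed.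

Step 3
Reactants: 6 3,5-bis(benzyloxy)-2-(trimethylsilyl)phenyl N-isopropylcarbamate
Product: 8 3,5-bis(benzyloxy)-2-(trimethylsilyl)phenyl trifluoromethanesulfonate, via silylphenol 7 (not isolated)
Conditions: Et2NH, DBU, MeCN, 40 °C; then PhNTf2, 23 °C
Reagents that add atoms: N-phenylbis(trifluoromethanesulfonimide), O=S(=O)(N(c1ccccc1)S(=O)(=O)C(F)(F)F)C(F)(F)F
Why: DBU-induced E1cB fragmentation of the N-monosubstituted carbamate (the isopropyl isocyanate is scavenged by Et2NH) should free the phenoxide, which is O-sulfonylated by PhNTf2 to the ortho-silyl aryl triflate; no stereocentre is formed.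

Step 4
Reactants: 9 methyl 3,5-dihydroxy-4-methoxybenzoate
Product: 10 methyl 3,5-bis(benzyloxy)-4-methoxybenzoate
Conditions: BnBr (2.4 equiv), K2CO3, DMF, 60 °C
Reagents that add atoms: benzyl bromide, BrCc1ccccc1
Why: Williamson etherification of both phenols should proceed cleanly, the ester and the aryl methyl ether being inert; no stereocentre is formed.

Step 5
Reactants: 10 methyl 3,5-bis(benzyloxy)-4-methoxybenzoate
Product: 11 [3,5-bis(benzyloxy)-4-methoxyphenyl]methanol
Conditions: LiAlH4, THF, 0 °C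
Reagents that add atoms: none
Why: Hydride reduction of the benzoate ester to the benzylic alcohol leaves benzyl and methyl aryl ethers untouched; no stereocentre is formed.

Step 6
Reactants: 11 [3,5-bis(benzyloxy)-4-methoxyphenyl]methanol
Product: 12 3,5-bis(benzyloxy)-4-methoxybenzaldehyde
Conditions: MnO2, CH2Cl2, 23 °C
Reagents that add atoms: none
Why: MnO2 oxidation of a benzylic alcohol should stop at the aldehyde under neutral conditions; no stereocentre is formed.

Step 7
Reactants: 12 3,5-bis(benzyloxy)-4-methoxybenzaldehyde; 13 methyl 2-(dimethoxyphosphoryl)-2-methoxyacetate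
Product: 14 methyl (Z)-3-[3,5-bis(benzyloxy)-4-methoxyphenyl]-2-methoxyprop-2-enoate
Conditions: NaH, THF, 0 → 23 °C
Reagents that add atoms: none
Why: Horner–Wadsworth–Emmons olefination with the stabilized α-methoxy phosphonate anion should give mainly the Z acrylate (aryl trans to the ester, the thermodynamically preferred elimination), the minor E isomer being removed by chromatography.

Step 8
Reactants: 14 methyl (Z)-3-[3,5-bis(benzyloxy)-4-methoxyphenyl]-2-methoxyprop-2-enoate
Product: 15 (Z)-3-[3,5-bis(benzyloxy)-4-methoxyphenyl]-2-methoxyprop-2-en-1-ol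
Conditions: i-Bu2AlH (2.5 equiv), CH2Cl2, −78 °C; aq. potassium sodium tartrate
Reagents that add atoms: none
Why: 1,2-Reduction of the conjugated ester by i-Bu2AlH at low temperature should give the allylic alcohol without touching the enol ether or its geometry.

Step 9
Reactants: 15 (Z)-3-[3,5-bis(benzyloxy)-4-methoxyphenyl]-2-methoxyprop-2-en-1-ol
Product: 16 (Z)-3-[3,5-bis(benzyloxy)-4-methoxyphenyl]-2-methoxyprop-2-enal
Conditions: MnO2, CH2Cl2, 23 °C
Reagents that add atoms: none
Why: MnO2 oxidation of the allylic alcohol should give the enal under neutral conditions that preserve the Z enol ether.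

Step 10
Reactants: 8 3,5-bis(benzyloxy)-2-(trimethylsilyl)phenyl trifluoromethanesulfonate; 16 (Z)-3-[3,5-bis(benzyloxy)-4-methoxyphenyl]-2-methoxyprop-2-enal
Product: 20 rac-5,7-bis(benzyloxy)-2-[3,5-bis(benzyloxy)-4-methoxyphenyl]-3-methoxy-2H-chromene, via aryne 17 (not isolated), via benzoxete 18 (not isolated), via o-quinone methide 19 (not isolated)
Conditions: CsF (3 equiv), MeCN, 25 → 50 °C, slow addition of 8 (1.3 equiv) to 16
Reagents that add atoms: none
Why: Fluoride-induced 1,2-elimination of 8 should give aryne 17, whose formal [2+2] cycloaddition with the aldehyde C=O of 16 (oxygen adds to C8a, the aryl anion at C4a closes on the carbonyl carbon) forms the O1–C8a and C4–C4a bonds in benzoxete 18, which opens by 4π electrocyclic ring opening to the ring-A-dearomatized o-quinone methide 19 and recloses by oxa-6π electrocyclization (O1–C2) to chromene 20 with rearomatization of ring A. The closest known reaction type is the annulation of arynes with α,β-unsaturated aldehydes to 2H-chromenes, run here on an α-alkoxy enal so that C3 arrives at the ketone oxidation level. The transient four-membered ring is closed by the stepwise polar [2+2], and ring C by the thermal disrotatory oxa-6π electrocyclization of the s-cis 1-oxatriene. The only new stereocentre, C2, is formed without control (racemate) on purpose, because it becomes epimerizable in 21 and is set in step 12. The step needs regioselectivity in the aryne addition, secured by the benzyloxy group at C5 next to aryne carbon C4a (inductive and distortion control sends the oxygen nucleophile to the remote carbon C8a and leaves the carbanion ortho to oxygen, overriding the weak effect of the C7 oxygen), and chemoselectivity for the C=O over the enol ether C=C and over capture of 19 by a second aryne, secured by the push-pull deactivation of the trisubstituted alkene, the fast intramolecular 6π closure and the low stationary aryne concentration.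

Step 11
Reactants: 20 rac-5,7-bis(benzyloxy)-2-[3,5-bis(benzyloxy)-4-methoxyphenyl]-3-methoxy-2H-chromene
Product: 21 rac-5,7-bis(benzyloxy)-2-[3,5-bis(benzyloxy)-4-methoxyphenyl]chroman-3-one
Conditions: 1 M aq. HCl, THF, 23 °C
Reagents that add atoms: water, O
Why: Acid-catalysed enol ether hydrolysis (protonation at C4, oxocarbenium ion at C3, collapse of the hemiketal) should unmask the C3 ketone while benzyl ethers survive; C2 stays racemic, which step 12 requires.

Step 12
Reactants: 21 rac-5,7-bis(benzyloxy)-2-[3,5-bis(benzyloxy)-4-methoxyphenyl]chroman-3-one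
Product: 22 (2R,3R)-5,7-bis(benzyloxy)-2-[3,5-bis(benzyloxy)-4-methoxyphenyl]chroman-3-ol
Conditions: RuCl2[(S)-xylBINAP][(S)-DAIPEN] (1 mol %), KOtBu (5 mol %), H2 (20 atm), i-PrOH/toluene, 25 °C
Reagents that add atoms: none
Why: Noyori asymmetric hydrogenation under dynamic kinetic resolution: base-mediated enolization at C2 (α to the ketone, benzylic and α-aryloxy) interconverts the enantiomers of 21 while the chiral ruthenium hydride reduces one of them much faster and delivers hydride anti to the C2 aryl group, so that C2 (R) and C3 (R) should be set together as the 2,3-cis alcohol, as is known for racemic α-aryl and α-aryloxy cycloalkanones.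

Step 13
Reactants: 22 (2R,3R)-5,7-bis(benzyloxy)-2-[3,5-bis(benzyloxy)-4-methoxyphenyl]chroman-3-ol; 23 3,4,5-tris(benzyloxy)benzoyl chloride
Product: 24 (2R,3R)-5,7-bis(benzyloxy)-2-[3,5-bis(benzyloxy)-4-methoxyphenyl]chroman-3-yl 3,4,5-tris(benzyloxy)benzoate
Conditions: Et3N, DMAP, CH2Cl2, 0 → 23 °C
Reagents that add atoms: none
Why: DMAP-catalysed acylation of the axial C3 alcohol by the acid chloride should proceed with retention, since no acidic stereocentre remains after reduction of the ketone.

Step 14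
Reactants: 24 (2R,3R)-5,7-bis(benzyloxy)-2-[3,5-bis(benzyloxy)-4-methoxyphenyl]chroman-3-yl 3,4,5-tris(benzyloxy)benzoate
Product: 25 4'-O-methylepigallocatechin-3-O-gallate
Conditions: H2 (1 atm), Pd(OH)2/C, THF/MeOH, 23 °C
Reagents that add atoms: none
Why: Hydrogenolysis of all seven benzyl ethers over Pd(OH)2/C should free the phenols while the aryl methyl ether, the gallate ester, the C2–O1 bond and both stereocentres are left untouched under mild pressure.

**Compound list**

1 | 3,5-bis(benzyloxy)phenol | Oc1cc(OCc2ccccc2)cc(OCc2ccccc2)c1 | starting material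
2 | 3,5-bis(benzyloxy)phenyl N-isopropylcarbamate | CC(C)NC(=O)Oc1cc(OCc2ccccc2)cc(OCc2ccccc2)c1 | intermediate
3 | 3,5-bis(benzyloxy)phenyl N-(tert-butyldimethylsilyl)-N-isopropylcarbamate | CC(C)N(C(=O)Oc1cc(OCc2ccccc2)cc(OCc2ccccc2)c1)[Si](C)(C)C(C)(C)C | intermediate (not isolated)
4 | 2-lithio derivative of 3 | CC(C)N(C(=O)Oc1cc(OCc2ccccc2)cc(OCc2ccccc2)c1[Li])[Si](C)(C)C(C)(C)C | intermediate (not isolated)
5 | 3,5-bis(benzyloxy)-2-(trimethylsilyl)phenyl N-(tert-butyldimethylsilyl)-N-isopropylcarbamate | CC(C)N(C(=O)Oc1cc(OCc2ccccc2)cc(OCc2ccccc2)c1[Si](C)(C)C)[Si](C)(C)C(C)(C)C | intermediate (not isolated)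
6 | 3,5-bis(benzyloxy)-2-(trimethylsilyl)phenyl N-isopropylcarbamate | CC(C)NC(=O)Oc1cc(OCc2ccccc2)cc(OCc2ccccc2)c1[Si](C)(C)C | intermediate
7 | 3,5-bis(benzyloxy)-2-(trimethylsilyl)phenol | Oc1cc(OCc2ccccc2)cc(OCc2ccccc2)c1[Si](C)(C)C | intermediate (not isolated)
8 | 3,5-bis(benzyloxy)-2-(trimethylsilyl)phenyl trifluoromethanesulfonate | C[Si](C)(C)c1c(OCc2ccccc2)cc(OCc2ccccc2)cc1OS(=O)(=O)C(F)(F)F | intermediate
9 | methyl 3,5-dihydroxy-4-methoxybenzoate | COC(=O)c1cc(O)c(OC)c(O)c1 | starting material
10 | methyl 3,5-bis(benzyloxy)-4-methoxybenzoate | COC(=O)c1cc(OCc2ccccc2)c(OC)c(OCc2ccccc2)c1 | intermediate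
11 | [3,5-bis(benzyloxy)-4-methoxyphenyl]methanol | OCc1cc(OCc2ccccc2)c(OC)c(OCc2ccccc2)c1 | intermediate
12 | 3,5-bis(benzyloxy)-4-methoxybenzaldehyde | O=Cc1cc(OCc2ccccc2)c(OC)c(OCc2ccccc2)c1 | intermediate
13 | methyl 2-(dimethoxyphosphoryl)-2-methoxyacetate | COC(=O)C(OC)P(=O)(OC)OC | starting material
14 | methyl (Z)-3-[3,5-bis(benzyloxy)-4-methoxyphenyl]-2-methoxyprop-2-enoate | COC(=O)/C(OC)=C/c1cc(OCc2ccccc2)c(OC)c(OCc2ccccc2)c1 | intermediate
15 | (Z)-3-[3,5-bis(benzyloxy)-4-methoxyphenyl]-2-methoxyprop-2-en-1-ol | OC/C(OC)=C/c1cc(OCc2ccccc2)c(OC)c(OCc2ccccc2)c1 | intermediate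
16 | (Z)-3-[3,5-bis(benzyloxy)-4-methoxyphenyl]-2-methoxyprop-2-enal | O=C/C(OC)=C/c1cc(OCc2ccccc2)c(OC)c(OCc2ccccc2)c1 | intermediate
17 | 3,5-bis(benzyloxy)benzyne (1,2-didehydro-3,5-bis(benzyloxy)benzene) | C1#CC(OCc2ccccc2)=CC(OCc2ccccc2)=C1 | intermediate (not isolated)
18 | 4,6-bis(benzyloxy)-2-{(Z)-2-[3,5-bis(benzyloxy)-4-methoxyphenyl]-1-methoxyethenyl}-2H-benzoxete (oxygen on the future C8a, carbon on the future C4a) | COc1c(OCc2ccccc2)cc(cc1OCc1ccccc1)/C=C(OC)/C1Oc2cc(OCc3ccccc3)cc(OCc3ccccc3)c21 | intermediate (not isolated)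
19 | s-cis o-quinone methide: 3,5-bis(benzyloxy)-6-{(Z)-3-[3,5-bis(benzyloxy)-4-methoxyphenyl]-2-methoxyprop-2-enylidene}cyclohexa-2,4-dien-1-one | COc1c(OCc2ccccc2)cc(cc1OCc1ccccc1)/C=C(OC)/C=C1\C(=O)C=C(OCc2ccccc2)C=C1OCc1ccccc1 | intermediate (not isolated)
20 | rac-5,7-bis(benzyloxy)-2-[3,5-bis(benzyloxy)-4-methoxyphenyl]-3-methoxy-2H-chromene (racemate, C2 unspecified) | COC1=Cc2c(OCc3ccccc3)cc(OCc3ccccc3)cc2OC1c1cc(OCc2ccccc2)c(OC)c(OCc2ccccc2)c1 | intermediate
21 | rac-5,7-bis(benzyloxy)-2-[3,5-bis(benzyloxy)-4-methoxyphenyl]chroman-3-one (racemate, C2 unspecified) | COc1c(OCc2ccccc2)cc(C2Oc3cc(OCc4ccccc4)cc(OCc4ccccc4)c3CC2=O)cc1OCc1ccccc1 | intermediate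
22 | (2R,3R)-5,7-bis(benzyloxy)-2-[3,5-bis(benzyloxy)-4-methoxyphenyl]chroman-3-ol (2,3-cis) | COc1c(OCc2ccccc2)cc([C@H]2Oc3cc(OCc4ccccc4)cc(OCc4ccccc4)c3C[C@H]2O)cc1OCc1ccccc1 | intermediate
23 | 3,4,5-tris(benzyloxy)benzoyl chloride | O=C(Cl)c1cc(OCc2ccccc2)c(OCc2ccccc2)c(OCc2ccccc2)c1 | starting material
24 | (2R,3R)-5,7-bis(benzyloxy)-2-[3,5-bis(benzyloxy)-4-methoxyphenyl]chroman-3-yl 3,4,5-tris(benzyloxy)benzoate | COc1c(OCc2ccccc2)cc([C@H]2Oc3cc(OCc4ccccc4)cc(OCc4ccccc4)c3C[C@H]2OC(=O)c2cc(OCc3ccccc3)c(OCc3ccccc3)c(OCc3ccccc3)c2)cc1OCc1ccccc1 | intermediate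
25 | 4'-O-methylepigallocatechin-3-O-gallate, (2R,3R) | COc1c(O)cc([C@H]2Oc3cc(O)cc(O)c3C[C@H]2OC(=O)c2cc(O)c(O)c(O)c2)cc1O | target

**Step count and risks**

Total step count: 14 steps. Longest linear sequence: 11 steps (9 → 25, steps 4 to 14); the ring A branch (steps 1 to 3) joins at step 10.

Steps most likely to fail:

1. Step 10 (key step). The aryne may be consumed in competing processes: [2+2] or ene reaction at the enol ether C=C, capture of the o-quinone methide by a second aryne, or addition with the wrong orientation. Any of these would lower the conversion to the chromene. Fallback, closing ring C through O1–C2 by known chalcone chemistry: it sets out from aldehyde 12, which is condensed (Claisen–Schmidt, KOH, EtOH/THF) with purchasable 1-[2,4-bis(benzyloxy)-6-hydroxyphenyl]ethanone (CC(=O)c1c(O)cc(OCc2ccccc2)cc1OCc1ccccc1) to the (E)-2'-hydroxychalcone F1. Reduction with NaBH4 (THF/EtOH, 65 °C) and cyclodehydration of the resulting allylic alcohol should give the racemic flav-3-ene F2. Hydroboration–oxidation (BH3·THF; NaOH, H2O2) should give the racemic 2,3-trans-flavan-3-ol F3, and Dess–Martin oxidation returns to the route at ketone 21, from which step 12 is run unchanged.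

2. Step 12. Racemization at C2 may be slower than reduction, or facial discrimination by the catalyst may be insufficient, which would erode the enantiomeric purity or the cis/trans selectivity; base-induced self-condensation of the ketone is a further risk. Fallback by diastereomer resolution: it sets out from 21, which is reduced with LiBH(s-Bu)3 (THF, −78 °C; attack anti to the C2 aryl group) to the racemic 2,3-cis-flavan-3-ol F4. Esterification with (S)-2-methoxy-2-phenylacetic acid (CO[C@H](C(=O)O)c1ccccc1; DCC, DMAP, CH2Cl2, 0 °C) should give the two diastereomeric esters, the (2R,3R) ester F5 and the (2S,3S) ester F6, which are separated by chromatography. Methanolysis of F5 (K2CO3, MeOH/THF) comes back to the route at alcohol 22.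

3. Step 2. Benzylic deprotonation of the benzyl ethers (followed by Wittig rearrangement) or anionic Fries migration of the carbamate may compete with ortho lithiation. Fallback by halogen–metal exchange instead of deprotonation: it sets out from phenol 1, which is brominated ortho to the hydroxyl group (N-bromosuccinimide, CH2Cl2, −78 °C; the regioisomer brominated para to the hydroxyl group is removed by chromatography) to 2-bromo-3,5-bis(benzyloxy)phenol F7. O-Silylation with (Me3Si)2NH (THF, 65 °C) gives the aryl trimethylsilyl ether F8. Bromine–lithium exchange with n-BuLi (THF, −78 °C) and 1,3 O→C silyl migration (retro-Brook rearrangement) should give the lithium 2-(trimethylsilyl)phenoxide F9, which is quenched in the same flask with Tf2O and comes back to the route at silyl triflate 8, so that steps 1 to 3 are bypassed.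

**Further compounds**

F1 | step 10 | (E)-1-[2,4-bis(benzyloxy)-6-hydroxyphenyl]-3-[3,5-bis(benzyloxy)-4-methoxyphenyl]prop-2-en-1-one | O=C(/C=C/c1cc(OCc2ccccc2)c(OC)c(OCc2ccccc2)c1)c1c(O)cc(OCc2ccccc2)cc1OCc1ccccc1
F2 | step 10 | rac-5,7-bis(benzyloxy)-2-[3,5-bis(benzyloxy)-4-methoxyphenyl]-2H-chromene (racemate, C2 unspecified) | COc1c(OCc2ccccc2)cc(C2C=Cc3c(OCc4ccccc4)cc(OCc4ccccc4)cc3O2)cc1OCc1ccccc1
F3 | step 10 | rac-(2R,3S)-5,7-bis(benzyloxy)-2-[3,5-bis(benzyloxy)-4-methoxyphenyl]chroman-3-ol (2,3-trans racemate, both enantiomers written) | COc1c(OCc2ccccc2)cc([C@H]2Oc3cc(OCc4ccccc4)cc(OCc4ccccc4)c3C[C@@H]2O)cc1OCc1ccccc1.COc1c(OCc2ccccc2)cc([C@@H]2Oc3cc(OCc4ccccc4)cc(OCc4ccccc4)c3C[C@H]2O)cc1OCc1ccccc1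
F4 | step 12 | rac-(2R,3R)-5,7-bis(benzyloxy)-2-[3,5-bis(benzyloxy)-4-methoxyphenyl]chroman-3-ol (2,3-cis racemate, both enantiomers written) | COc1c(OCc2ccccc2)cc([C@H]2Oc3cc(OCc4ccccc4)cc(OCc4ccccc4)c3C[C@H]2O)cc1OCc1ccccc1.COc1c(OCc2ccccc2)cc([C@@H]2Oc3cc(OCc4ccccc4)cc(OCc4ccccc4)c3C[C@@H]2O)cc1OCc1ccccc1
F5 | step 12 | (2R,3R)-5,7-bis(benzyloxy)-2-[3,5-bis(benzyloxy)-4-methoxyphenyl]chroman-3-yl (S)-2-methoxy-2-phenylacetate | COc1c(OCc2ccccc2)cc([C@H]2Oc3cc(OCc4ccccc4)cc(OCc4ccccc4)c3C[C@H]2OC(=O)[C@@H](OC)c2ccccc2)cc1OCc1ccccc1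
F6 | step 12 | (2S,3S)-5,7-bis(benzyloxy)-2-[3,5-bis(benzyloxy)-4-methoxyphenyl]chroman-3-yl (S)-2-methoxy-2-phenylacetate | COc1c(OCc2ccccc2)cc([C@@H]2Oc3cc(OCc4ccccc4)cc(OCc4ccccc4)c3C[C@@H]2OC(=O)[C@@H](OC)c2ccccc2)cc1OCc1ccccc1
F7 | step 2 | 2-bromo-3,5-bis(benzyloxy)phenol | Oc1cc(OCc2ccccc2)cc(OCc2ccccc2)c1Br
F8 | step 2 | [2-bromo-3,5-bis(benzyloxy)phenoxy]trimethylsilane | C[Si](C)(C)Oc1cc(OCc2ccccc2)cc(OCc2ccccc2)c1Br
F9 | step 2 | lithium 3,5-bis(benzyloxy)-2-(trimethylsilyl)phenoxide | [Li+].[O-]c1cc(OCc2ccccc2)cc(OCc2ccccc2)c1[Si](C)(C)C
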